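**Retrosynthetic overview**
1. Target ⇐ macrocyclic 15β,16β‑epoxide (acid hydrolysis at allylic C‑16) ⇐ 11‑membered ring closed last at C‑7–C‑8 by intramolecular B‑alkyl Suzuki coupling.
2. C‑1–C‑2 from a ligand‑controlled Nozaki–Hiyama–Kishi coupling of a C‑1 enol triflate with (S)‑4‑methylhex‑5‑enal (from (S)‑citronellene, which supplies C‑5).
3. C‑8=C‑9(Me) and the C‑8 triflate from α′‑methylation and enol triflation of an epoxy ketone; the C‑1 acetyl from homologation of a C‑11 ketone through an enol ether.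
4. Key step: NHC‑catalysed intramolecular Stetter reaction (acyl anion at C‑11 onto enone β‑carbon C‑10) desymmetrises an achiral 4,4‑disubstituted cyclohexadienone made from p‑cresol, and sets C‑10 and quaternary C‑14.
5. Ring order: six‑membered ring (p‑cresol, dearomatised) → five‑membered ring (Stetter) → eleven‑membered ring (Suzuki).

**Assumptions**
- Numbering: atoms are numbered C‑1…C‑16 along the ring atoms of the given SMILES (C‑1 bears the methylene, C‑2 OAc, C‑5 Me, C‑8=C‑9, C‑10/C‑14 ring fusion, C‑15/C‑16 diol); the target is then (2S,5R,10S,11R,14S,15R,16R), and β means the face of the C‑14 methyl. Intermediates keep this numbering.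
- Reagents: the triazolium precatalyst, the Horner–Wittig phosphine oxide and the NHK ligand are taken as known reagents made separately and are not counted as steps.

**Route**

Step 1
Reactants: 1 p‑cresol; 2 allyltrimethylsilane
Product: 3 4‑allyl‑4‑methylcyclohexa‑2,5‑dien‑1‑one
Conditions: PhI(OAc)2, (CF3)2CHOH, −10 °C → rt
Reagents that add atoms: none
Why: Oxidative dearomatisation of the phenol to a phenoxenium ion, trapped at the para carbon by the allylsilane (Hosomi–Sakurai‑type allylation), gives the achiral 4,4‑disubstituted dienone in one step.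

Step 2
Reactants: 3 4‑allyl‑4‑methylcyclohexa‑2,5‑dien‑1‑one
Product: 4 3‑(1‑methyl‑4‑oxocyclohexa‑2,5‑dien‑1‑yl)propanal
Conditions: PdCl2(PhCN)2 (10 mol%), CuCl2·2H2O (10 mol%), AgNO2 (5 mol%), O2 (1 atm), t‑BuOH/MeNO2, rt
Reagents that add atoms: dioxygen, O=O
Why: Aldehyde‑selective (anti‑Markovnikov, nitrite‑modified) Wacker oxidation of the terminal alkene next to a quaternary carbon; the electron‑poor dienone alkenes do not react.

Step 3
Reactants: 4 3‑(1‑methyl‑4‑oxocyclohexa‑2,5‑dien‑1‑yl)propanal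
Product: 5 (3aR,7aS)‑3a‑methyl‑2,3,3a,7a‑tetrahydro‑1H‑indene‑1,6(7H)‑dione
Conditions: aminoindanol‑derived N‑C6F5 triazolium tetrafluoroborate (10 mol%, enantiomer giving 3aR,7aS), KHMDS (10 mol%), toluene, rt
Reagents that add atoms: none
Why: NHC‑catalysed intramolecular Stetter reaction: the Breslow acyl anion at C‑11 adds 5‑exo to one of the two enantiotopic enone β‑carbons (C‑10), which enforces the cis ring fusion and lets the chiral carbene set C‑10 and the quaternary C‑14 together.

Step 4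
Reactants: 5 cis‑hydrindene‑1,6‑dione
Product: 7 11‑(1‑methoxyethylidene) enone (E/Z mixture), via lithium alkoxide adduct 6 (not isolated)
Conditions: Ph2P(O)CH(OMe)CH3, LDA, THF, −78 °C; add 5; then t‑BuOK, 0 °C → rt
Reagents that add atoms: (1‑methoxyethyl)diphenylphosphine oxide, CC(OC)P(=O)(c1ccccc1)c1ccccc1
Why: Horner–Wittig olefination in which the hard phosphoryl carbanion adds to the saturated cyclopentanone in preference to the less electrophilic conjugated C‑8 ketone; the enol ether is a base‑stable latent acetyl group.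

Step 5
Reactants: 7 11‑(1‑methoxyethylidene) enone
Product: 8 15β,16β‑epoxy ketone
Conditions: 30% H2O2, NaOH (cat.), MeOH, 0 °C
Reagents that add atoms: hydrogen peroxide, OO
Why: Weitz–Scheffer nucleophilic epoxidation of the enone; hydroperoxide adds axially to C‑15 on the convex face (syn to the angular methyl, anti to the cyclopentane) to give the β‑epoxide, and the electron‑rich enol ether is untouched.

Step 6
Reactants: 8 15β,16β‑epoxy ketone
Product: 10 9‑methyl epoxy ketone (C‑9 epimers), via lithium enolate 9 (not isolated)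
Conditions: LDA, THF, −78 °C; MeI, −78 → −20 °C
Reagents that add atoms: iodomethane, CI
Why: Kinetic enolate alkylation that is regiospecific because the epoxy ketone can enolise only towards C‑9 (the oxirane C‑16–H is not enolisable); the C‑9 configuration is irrelevant since C‑9 becomes sp2.

Step 7
Reactants: 10 9‑methyl epoxy ketone
Product: 12 C‑8 enol triflate, via potassium enolate 11 (not isolated)
Conditions: KHMDS, THF, −78 → 0 °C; PhNTf2
Reagents that add atoms: N‑phenylbis(trifluoromethanesulfonimide), O=S(=O)(N(c1ccccc1)S(=O)(=O)C(F)(F)F)C(F)(F)F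
Why: Enol triflate formation from the only possible (tetrasubstituted) enolate fixes the C‑8=C‑9 double bond with the methyl on C‑9 and installs the cross‑coupling handle.

Step 8
Reactants: 12 C‑8 enol triflate
Product: 13 11α‑acetyl epoxy enol triflate (H‑11β)
Conditions: aq. oxalic acid, THF, 0 °C
Reagents that add atoms: water, O
Why: Enol ether hydrolysis in which rate‑limiting C‑protonation of C‑11 occurs from the convex β‑face (away from the six‑membered ring), so the acetyl group ends on the α‑face; the mild acid neither enolises the ketone nor opens the deactivated epoxide.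

Step 9
Reactants: 13 11α‑acetyl epoxy enol triflate
Product: 15 bis(enol triflate), via potassium enolate 14 (not isolated)
Conditions: KHMDS, THF, −78 °C; PhNTf2, −78 °C
Reagents that add atoms: N‑phenylbis(trifluoromethanesulfonimide), O=S(=O)(N(c1ccccc1)S(=O)(=O)C(F)(F)F)C(F)(F)F
Why: Kinetic deprotonation of the methyl ketone at CH3 followed by O‑triflation (enol triflate formation) creates the C‑1(OTf)=CH2 unit and removes the acidity at C‑11, locking its configuration.

Step 10
Reactants: 16 (S)‑β‑citronellene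
Product: 18 (S)‑4‑methylhex‑5‑enal, via ozonide 17 (not isolated)
Conditions: O3, CH2Cl2, −78 °C (Sudan III end point); Me2S, −78 °C → rt
Reagents that add atoms: ozone, [O-][O+]=O
Why: Chemoselective ozonolysis of the electron‑rich trisubstituted alkene in the presence of the monosubstituted vinyl group; the C‑5 stereocentre comes from the chiral pool.

Step 11
Reactants: 15 bis(enol triflate); 18 (S)‑4‑methylhex‑5‑enal
Product: 19 (2S)‑allylic alcohol
Conditions: CrCl2 (3 equiv), NiCl2 (2 mol%), Kishi‑type oxazoline–sulfonamide ligand (enantiomer giving 2S), Et3N, THF, rt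
Reagents that add atoms: none
Why: Nozaki–Hiyama–Kishi coupling in which nickel inserts only into the unhindered 1,1‑disubstituted C‑1 triflate (the tetrasubstituted C‑8 triflate is inert) and the chiral ligand on chromium sets the 2S carbinol.

Step 12
Reactants: 19 (2S)‑allylic alcohol
Product: 21 macrocyclic epoxy alcohol, via bis‑boron intermediate 20 (not isolated)
Conditions: 9‑BBN‑H (2.2 equiv), THF, 0 °C → rt; then slow addition to Pd(dppf)Cl2 (20 mol%), AsPh3, Cs2CO3, DMF/THF/H2O, 50 °C, 2 mM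
Reagents that add atoms: none
Why: Anti‑Markovnikov hydroboration of the monosubstituted vinyl group (the C‑1 methylene is shielded by the adjacent O‑boryl group and two tertiary carbons) followed by intramolecular B‑alkyl Suzuki–Miyaura coupling with the C‑8 enol triflate closes the 11‑membered ring at C‑7–C‑8.

Step 13
Reactants: 21 macrocyclic epoxy alcohol
Product: 22 macrocyclic epoxy acetate
Conditions: Ac2O, pyridine, DMAP (cat.), CH2Cl2, 0 °C → rt
Reagents that add atoms: acetic anhydride, CC(=O)OC(C)=O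
Why: Acylation of the only free hydroxyl, since the diol is still masked as the epoxide.

Step 14
Reactants: 22 macrocyclic epoxy acetate
Product: 23 target (CNP0192310.1)
Conditions: HClO4 (cat.), THF/H2O (3:1), 0 °C
Reagents that add atoms: water, O
Why: Acid‑catalysed vinyl epoxide hydrolysis in which water attacks the allylic, non‑neopentyl C‑16 with inversion from the α‑face while C‑15 keeps its β‑oxygen, giving the trans 15β,16α‑diol (SN2‑type ring opening).

**Compound list**
1 | p‑cresol (4‑methylphenol) | Cc1ccc(O)cc1 | starting material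
2 | allyltrimethylsilane | C=CC[Si](C)(C)C | starting material
3 | 4‑allyl‑4‑methylcyclohexa‑2,5‑dien‑1‑one | C=CCC1(C)C=CC(=O)C=C1 | intermediate
4 | 3‑(1‑methyl‑4‑oxocyclohexa‑2,5‑dien‑1‑yl)propanal | O=CCCC1(C)C=CC(=O)C=C1 | intermediate
5 | (3aR,7aS)‑3a‑methyl‑2,3,3a,7a‑tetrahydro‑1H‑indene‑1,6(7H)‑dione (cis‑fused; C‑11 ketone, C‑8 enone with C‑15=C‑16) | O=C1CC[C@]2(C)C=CC(=O)C[C@H]12 | intermediate
6 | lithium alkoxide from addition of Ph2P(O)C(Li)(OMe)CH3 to the C‑11 ketone of 5 (C‑11–O on the α‑face; P‑bearing carbon as epimers) | [Li+].[O-][C@]1(C(C)(OC)P(=O)(c3ccccc3)c3ccccc3)CC[C@]2(C)C=CC(=O)C[C@H]12 | intermediate (not isolated)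
7 | 11‑(1‑methoxyethylidene) derivative of 5 (C‑8 enone kept; E/Z mixture) | COC(C)=C1CC[C@]2(C)C=CC(=O)C[C@H]12 | intermediate
8 | 15β,16β‑epoxy‑11‑(1‑methoxyethylidene) 8‑ketone | COC(C)=C1CC[C@]2(C)[C@H]3O[C@H]3C(=O)C[C@H]12 | intermediate
9 | lithium C‑8(O)=C‑9 enolate of 8 | [Li+].COC(C)=C1CC[C@]2(C)[C@H]3O[C@H]3C([O-])=C[C@H]12 | intermediate (not isolated)
10 | 9‑methyl derivative of 8 (C‑9 epimers) | COC(C)=C1CC[C@]2(C)[C@H]3O[C@H]3C(=O)C(C)[C@H]12 | intermediate
11 | potassium tetrasubstituted C‑8(O)=C‑9 enolate of 10 | [K+].COC(C)=C1CC[C@]2(C)[C@H]3O[C@H]3C([O-])=C(C)[C@H]12 | intermediate (not isolated)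
12 | C‑8 enol triflate (C‑8=C‑9 with 9‑methyl), 15β,16β‑epoxide, 11‑(1‑methoxyethylidene) | COC(C)=C1CC[C@]2(C)[C@H]3O[C@H]3C(OS(=O)(=O)C(F)(F)F)=C(C)[C@H]12 | intermediate
13 | 11α‑acetyl (H‑11β) 15β,16β‑epoxy C‑8 enol triflate | CC(=O)[C@@H]1CC[C@]2(C)[C@H]3O[C@H]3C(OS(=O)(=O)C(F)(F)F)=C(C)[C@H]12 | intermediate
14 | potassium terminal (CH2=C‑O) enolate of 13 | [K+].C=C([O-])[C@@H]1CC[C@]2(C)[C@H]3O[C@H]3C(OS(=O)(=O)C(F)(F)F)=C(C)[C@H]12 | intermediate (not isolated)
15 | bis(enol triflate): C‑1(OTf)=CH2 on C‑11 (α) and C‑8(OTf)=C‑9 | C=C(OS(=O)(=O)C(F)(F)F)[C@@H]1CC[C@]2(C)[C@H]3O[C@H]3C(OS(=O)(=O)C(F)(F)F)=C(C)[C@H]12 | intermediate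
16 | (S)‑β‑citronellene, (S)‑3,7‑dimethylocta‑1,6‑diene | CC(C)=CCC[C@H](C)C=C | starting material
17 | ozonide (1,2,4‑trioxolane) of the trisubstituted alkene of 16 | CC1(C)OOC(CC[C@H](C)C=C)O1 | intermediate (not isolated)
18 | (S)‑4‑methylhex‑5‑enal | O=CCC[C@H](C)C=C | intermediate
19 | (2S)‑allylic alcohol: C‑1(=CH2) joined to C‑2(OH) of the (5S)‑methylhexenyl chain, C‑8 enol triflate and β‑epoxide intact | C=C([C@@H](O)CC[C@H](C)C=C)[C@@H]1CC[C@]2(C)[C@H]3O[C@H]3C(OS(=O)(=O)C(F)(F)F)=C(C)[C@H]12 | intermediate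
20 | C‑7 alkyl‑9‑BBN, C‑2 O‑(9‑BBN) borinate of 19 | C=C([C@@H](OB4C5CCCC4CCC5)CC[C@H](C)CCB6C7CCCC6CCC7)[C@@H]1CC[C@]2(C)[C@H]3O[C@H]3C(OS(=O)(=O)C(F)(F)F)=C(C)[C@H]12 | intermediate (not isolated)
21 | macrocyclic (2S)‑alcohol with 15β,16β‑epoxide (full 5‑6‑11 skeleton) | C=C1[C@@H](O)CC[C@H](C)CCC2=C(C)[C@@H]3[C@H]1CC[C@]3(C)[C@H]4O[C@@H]24 | intermediate
22 | 2‑O‑acetate of 21 | C=C1[C@@H](OC(C)=O)CC[C@H](C)CCC2=C(C)[C@@H]3[C@H]1CC[C@]3(C)[C@H]4O[C@@H]24 | intermediate
23 | (2S,5R,10S,11R,14S,15R,16R)‑2‑acetoxy‑15,16‑diol, CNP0192310.1 | C=C1[C@@H](OC(C)=O)CC[C@H](C)CCC2=C(C)[C@@H]3[C@H]1CC[C@]3(C)[C@@H](O)[C@@H]2O | target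

**Totals**
Total step count: 14. Longest linear sequence: 13 steps (steps 1–9 and 11–14; step 10 makes the side‑chain aldehyde).

**Three steps most likely to fail**

Step 4 may fail because the bulky α‑methoxy phosphoryl carbanion could enolise the α‑branched cyclopentanone instead of adding, and it has to form a tetrasubstituted enol ether. The fallback sets out from 5 and comes back at 13, and sets C‑11 by hydroboration instead of protonation. Wittig ethylidenation (EtPPh3Br, t‑BuOK, THF) gives the 11‑ethylidene enone F1. The epoxidation, methylation and triflation of steps 5–7 are run on it unchanged and give the epoxy ketone F2, the 9‑methyl ketone F3 and the C‑8 enol triflate F4. Hydroboration–oxidation (BH3·THF, 0 °C; NaBO3) of the exocyclic alkene from the convex face puts H‑11 on the β‑face and gives the 1‑hydroxyethyl compound F5. Dess–Martin oxidation then gives 13. This costs one extra step.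

Step 12 may fail because it closes a medium ring by reductive elimination at a hindered, tetrasubstituted enol triflate. The fallback sets out from 13 and comes back at 21, closing the ring at C‑1–C‑2 instead. Hydroboration of 16 with 9‑BBN gives the alkylborane F6, which is coupled intermolecularly with the C‑8 triflate of 13 (Pd(dppf)Cl2, K3PO4, DMF) to the side‑chain methyl ketone F7. KHMDS/PhNTf2 at −78 °C gives the C‑1 enol triflate F8. OsO4 (cat.)/NaIO4/2,6‑lutidine cleaves only the trisubstituted side‑chain alkene and gives the aldehyde F9. An intramolecular Nozaki–Hiyama–Kishi reaction (CrCl2, NiCl2 cat., THF/DMSO, high dilution) closes the ring to 21; the C‑2 configuration is then under macrocyclic rather than ligand control.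

Step 14 may fail because the protonated epoxide sits next to a tetrasubstituted alkene, so SN2′ attack at C‑9 or elimination can compete with attack at C‑16. The fallback sets out from 19 and comes back at 23, and opens the epoxide while the neighbouring alkene is still the electron‑poor enol triflate. Ac2O/pyridine gives the acetate F10. Aqueous HClO4 in dioxane (40 °C) opens the epoxide by SN2 attack at C‑16 (C‑15 is neopentyl and no allyl cation can form) and gives the 15β,16α‑diol F11. 9‑BBN (3.3 equiv) gives the alkylborane F12, and the intramolecular Suzuki coupling under the step‑12 conditions then delivers 23 directly.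

**Further compounds**
F1 | step 4 | 11‑ethylidene analogue of 7 (E/Z mixture) | CC=C1CC[C@]2(C)C=CC(=O)C[C@H]12
F2 | step 4 | 15β,16β‑epoxy‑11‑ethylidene 8‑ketone | CC=C1CC[C@]2(C)[C@H]3O[C@H]3C(=O)C[C@H]12
F3 | step 4 | 9‑methyl derivative of F2 (C‑9 epimers) | CC=C1CC[C@]2(C)[C@H]3O[C@H]3C(=O)C(C)[C@H]12
F4 | step 4 | 11‑ethylidene C‑8 enol triflate | CC=C1CC[C@]2(C)[C@H]3O[C@H]3C(OS(=O)(=O)C(F)(F)F)=C(C)[C@H]12
F5 | step 4 | 11α‑(1‑hydroxyethyl) (H‑11β) epoxy C‑8 enol triflate (carbinol epimers) | CC(O)[C@@H]1CC[C@]2(C)[C@H]3O[C@H]3C(OS(=O)(=O)C(F)(F)F)=C(C)[C@H]12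
F6 | step 12 | B‑[(R)‑3,7‑dimethyloct‑6‑en‑1‑yl]‑9‑borabicyclo[3.3.1]nonane | CC(C)=CCC[C@H](C)CCB1C2CCCC1CCC2
F7 | step 12 | 11α‑acetyl epoxide with the (3S)‑3,7‑dimethyloct‑6‑enyl chain on C‑8 | CC(=O)[C@@H]1CC[C@]2(C)[C@H]3O[C@H]3C(CC[C@@H](C)CCC=C(C)C)=C(C)[C@H]12
F8 | step 12 | C‑1 enol triflate of F7 | C=C(OS(=O)(=O)C(F)(F)F)[C@@H]1CC[C@]2(C)[C@H]3O[C@H]3C(CC[C@@H](C)CCC=C(C)C)=C(C)[C@H]12
F9 | step 12 | C‑2 aldehyde from cleavage of the side‑chain alkene of F8 | C=C(OS(=O)(=O)C(F)(F)F)[C@@H]1CC[C@]2(C)[C@H]3O[C@H]3C(CC[C@@H](C)CCC=O)=C(C)[C@H]12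
F10 | step 14 | 2‑O‑acetate of 19 | C=C([C@@H](OC(C)=O)CC[C@H](C)C=C)[C@@H]1CC[C@]2(C)[C@H]3O[C@H]3C(OS(=O)(=O)C(F)(F)F)=C(C)[C@H]12
F11 | step 14 | 15β,16α‑diol from F10 (C‑8 enol triflate, 2‑acetate) | C=C([C@@H](OC(C)=O)CC[C@H](C)C=C)[C@@H]1CC[C@]2(C)[C@@H](O)[C@H](O)C(OS(=O)(=O)C(F)(F)F)=C(C)[C@H]12
F12 | step 14 | C‑7 alkyl‑9‑BBN derivative of F11 (diol drawn free) | C=C([C@@H](OC(C)=O)CC[C@H](C)CCB4C5CCCC4CCC5)[C@@H]1CC[C@]2(C)[C@@H](O)[C@H](O)C(OS(=O)(=O)C(F)(F)F)=C(C)[C@H]12
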